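## Retrosynthetic overview

- The angelate is installed last by Mitsunobu inversion of a 2β-alcohol. The tetrahydrofuran ring comes from 5-exo opening of a 4α,5α-epoxide by the 11-OH, which sets C4 and C5 together.
- The cis γ-lactone comes from iodolactonization of a Δ8 acid. The C7–C11 bond comes from an Ireland–Claisen rearrangement of a C9 allylic glycolate, and the C11 methyl from convex-face enolate methylation.
- The seven-membered ring comes from ring-closing metathesis of an allyl group with a vinyl ketone.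
- The C1–C10 bond, the C1 and C10 stereocenters and the C4=C5 alkene come from the key Ireland–Claisen rearrangement of a tertiary cyclopentenyl propanoate, made from (R)-4-silyloxycyclopentenone.
- Ring order: five-membered carbocycle (bought), then seven-membered ring, then lactone, then tetrahydrofuran.

Assumption: (R)-4-(tert-butyldimethylsilyloxy)cyclopent-2-en-1-one 1 is bought as the single enantiomer and is the only source of chirality; locants C1–C15 and α/β in names of bicyclic and later compounds are the guaiane locants of the target (β = face of the lactone oxygen on C8; the C10 methyl is α throughout).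

## Route

Step 1
Reactants: 1 (R)-4-(tert-butyldimethylsilyloxy)cyclopent-2-en-1-one
Product: 2 (R)-4-(tert-butyldimethylsilyloxy)-2-iodocyclopent-2-en-1-one
Conditions: I2, pyridine, CH2Cl2, 0 → 25 °C
Reagents that add atoms: iodine II
Why: Pyridine-mediated α-iodination of the enone (conjugate addition, iodination, elimination) leaves the silyl ether and the stereocenter untouched.

Step 2
Reactants: 2 (R)-4-(tert-butyldimethylsilyloxy)-2-iodocyclopent-2-en-1-one; 3 allyltributylstannane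
Product: 4 (R)-4-(tert-butyldimethylsilyloxy)-2-(prop-2-enyl)cyclopent-2-en-1-one
Conditions: PdCl2(PhCN)2 (5 mol %), AsPh3, CuI, NMP, 60 °C
Reagents that add atoms: allyltributylstannane C=CC[Sn](CCCC)(CCCC)CCCC
Why: Stille coupling of the α-iodoenone brings in C6–C8 under neutral conditions that the base-sensitive 4-silyloxy enone tolerates.

Step 3
Reactants: 4 (R)-4-(tert-butyldimethylsilyloxy)-2-(prop-2-enyl)cyclopent-2-en-1-one; 5 propanoyl chloride
Product: 7 (1S,4R)-4-(tert-butyldimethylsilyloxy)-1-methyl-2-(prop-2-enyl)cyclopent-2-enyl propanoate, via lithium tert-alkoxide 6 (not isolated)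
Conditions: MeLi, THF, −78 °C; then EtCOCl, −78 → 0 °C
Reagents that add atoms: methyllithium C[Li]; propanoyl chloride CCC(Cl)=O
Why: MeLi adds 1,2 to the enone on the face opposite the silyloxy group (new C–O bond cis to OTBS) and the hindered tertiary alkoxide is acylated in the same flask.

Step 4
Reactants: 7 (1S,4R)-4-(tert-butyldimethylsilyloxy)-1-methyl-2-(prop-2-enyl)cyclopent-2-enyl propanoate
Product: 9 (2S)-2-[(1S,5R)-5-(tert-butyldimethylsilyloxy)-3-methyl-2-(prop-2-enyl)cyclopent-2-enyl]propanoic acid, via silyl ketene acetal 8 (not isolated)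
Conditions: LiN(iPr)2, THF–DMPU (4:1), −78 °C; Me3SiCl; → 50 °C; then 1 M HCl
Reagents that add atoms: none
Why: Ireland–Claisen [3,3]-sigmatropic rearrangement delivers C10 to C1 suprafacially on the face of the departing C4–O bond (cis to OTBS) and moves the alkene to C4=C5; the (Z)-ketene acetal reacts through a boat transition state (the chair is blocked by the ring and the cis silyloxy group) with the methyl outward, which gives the 10α-methyl configuration.

Step 5
Reactants: 9 (2S)-2-[(1S,5R)-5-(tert-butyldimethylsilyloxy)-3-methyl-2-(prop-2-enyl)cyclopent-2-enyl]propanoic acid; 10 N,O-dimethylhydroxylamine hydrochloride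
Product: 11 (2S)-2-[(1S,5R)-5-(tert-butyldimethylsilyloxy)-3-methyl-2-(prop-2-enyl)cyclopent-2-enyl]-N-methoxy-N-methylpropanamide
Conditions: 1,1′-carbonyldiimidazole, CH2Cl2, 0 → 25 °C; then MeNHOMe·HCl
Reagents that add atoms: N,O-dimethylhydroxylamine hydrochloride CNOC.Cl
Why: Amidation through the acyl imidazolide gives the Weinreb amide without epimerizing C10.

Step 6
Reactants: 11 the Weinreb amide; 12 vinylmagnesium bromide
Product: 13 (4S)-4-[(1S,5R)-5-(tert-butyldimethylsilyloxy)-3-methyl-2-(prop-2-enyl)cyclopent-2-enyl]pent-1-en-3-one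
Conditions: CH2=CHMgBr, THF, 0 °C; cold 1 M HCl quench
Reagents that add atoms: vinylmagnesium bromide C=C[Mg]Br
Why: The chelated tetrahedral adduct of the Weinreb amide stops the Grignard addition at the vinyl ketone.

Step 7
Reactants: 13 (4S)-4-[(1S,5R)-5-(tert-butyldimethylsilyloxy)-3-methyl-2-(prop-2-enyl)cyclopent-2-enyl]pent-1-en-3-one
Product: 14 2β-(tert-butyldimethylsilyloxy)-11,12,13-trinor-1αH-guaia-4,7-dien-9-one (1S,2R,10S)
Conditions: second-generation Grubbs catalyst (H2IMes)(PCy3)Cl2Ru=CHPh (5 mol %), CH2Cl2, 40 °C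
Reagents that add atoms: none
Why: Ring-closing metathesis joins the vinyl ketone and the allyl group into the cycloheptenone while the tetrasubstituted C4=C5 alkene is inert to the catalyst.

Step 8
Reactants: 14 2β-(tert-butyldimethylsilyloxy)-11,12,13-trinor-1αH-guaia-4,7-dien-9-one
Product: 15 2β-(tert-butyldimethylsilyloxy)-11,12,13-trinor-1αH-guaia-4,7-dien-9β-ol (1S,2R,9S,10S)
Conditions: NaBH4, CeCl3·7H2O, MeOH, −78 → 0 °C
Reagents that add atoms: none
Why: Luche 1,2-reduction with the small hydride entering on the α face, as in axial-type attack on 2-alkylcycloalkanones, gives the pseudo-equatorial 9β-alcohol trans to the 10α-methyl.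

Step 9
Reactants: 15 2β-(tert-butyldimethylsilyloxy)-11,12,13-trinor-1αH-guaia-4,7-dien-9β-ol; 16 2-(tert-butyldimethylsilyloxy)acetic acid
Product: 17 2β-(tert-butyldimethylsilyloxy)-11,12,13-trinor-1αH-guaia-4,7-dien-9β-yl (tert-butyldimethylsilyloxy)acetate
Conditions: dicyclohexylcarbodiimide, 4-(dimethylamino)pyridine (cat.), CH2Cl2, 0 → 25 °C
Reagents that add atoms: 2-(tert-butyldimethylsilyloxy)acetic acid CC(C)(C)[Si](C)(C)OCC(O)=O
Why: Steglich esterification acylates the secondary allylic alcohol with retention at C9.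

Step 10
Reactants: 17 2β-(tert-butyldimethylsilyloxy)-11,12,13-trinor-1αH-guaia-4,7-dien-9β-yl (tert-butyldimethylsilyloxy)acetate
Product: 19 2β,11-bis(tert-butyldimethylsilyloxy)-13-nor-1αH,7αH-guaia-4,8-dien-12-oic acid (C11 epimers), via silyl ketene acetal 18 (not isolated)
Conditions: LiN(iPr)2, Me3SiCl, THF, −78 → 25 °C; then aqueous citric acid
Reagents that add atoms: none
Why: The second Ireland–Claisen rearrangement transfers the glycolate carbon across the ring suprafacially from the 9β-oxygen to the β face of C7 and shifts the alkene to C8=C9; the C11 configuration does not matter because it is reset in step 13.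

Step 11
Reactants: 19 2β,11-bis(tert-butyldimethylsilyloxy)-13-nor-1αH,7αH-guaia-4,8-dien-12-oic acid
Product: 20 9α-iodo-2β,11-bis(tert-butyldimethylsilyloxy)-13-nor-1αH,7αH,8αH-guai-4-en-12,8-olide (C11 epimers)
Conditions: I2, NaHCO3, MeCN–H2O, 0 °C, dark
Reagents that add atoms: iodine II
Why: Iodolactonization: the carboxylate on the β face attacks C8 5-exo anti to the iodonium ion, which gives the cis-fused γ-lactone (8β-O) and the 9α-iodide.

Step 12
Reactants: 20 9α-iodo-2β,11-bis(tert-butyldimethylsilyloxy)-13-nor-1αH,7αH,8αH-guai-4-en-12,8-olide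
Product: 21 2β,11-bis(tert-butyldimethylsilyloxy)-13-nor-1αH,7αH,8αH-guai-4-en-12,8-olide (C11 epimers)
Conditions: Bu3SnH, AIBN (cat.), toluene, 80 °C
Reagents that add atoms: none
Why: Radical chain reduction removes the secondary iodide; the lactone, silyl ethers and the tetrasubstituted alkene do not react.

Step 13
Reactants: 21 2β,11-bis(tert-butyldimethylsilyloxy)-13-nor-1αH,7αH,8αH-guai-4-en-12,8-olide
Product: 22 (11S)-2β,11-bis(tert-butyldimethylsilyloxy)-1αH,7αH,8αH-guai-4-en-12,8-olide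
Conditions: LiN(iPr)2, THF, −78 °C; then MeI, DMPU, −78 → −20 °C
Reagents that add atoms: iodomethane IC
Why: Both C11 epimers give the same lactone enolate, which is methylated on its convex face (the side of H7 and H8), so the methyl ends exo and the silyloxy group endo towards C6.

Step 14
Reactants: 22 (11S)-2β,11-bis(tert-butyldimethylsilyloxy)-1αH,7αH,8αH-guai-4-en-12,8-olide
Product: 23 (11S)-4α,5α-epoxy-2β,11-bis(tert-butyldimethylsilyloxy)-1αH,7αH,8αH-guaian-12,8-olide
Conditions: mCPBA, CH2Cl2, 0 °C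
Reagents that add atoms: 3-chloroperoxybenzoic acid OOC(=O)c1cccc(Cl)c1
Why: Prilezhaev epoxidation of the only alkene occurs on the α face because the β face is shielded by the 2β-silyloxy group and the C1–C10 bond.

Step 15
Reactants: 23 (11S)-4α,5α-epoxy-2β,11-bis(tert-butyldimethylsilyloxy)-1αH,7αH,8αH-guaian-12,8-olide
Product: 25 (11S)-5β,11-epoxy-2β,4α-dihydroxy-1αH,7αH,8αH-guaian-12,8-olide, via epoxy diol 24 (not isolated)
Conditions: Bu4NF, AcOH, THF, 25 → 40 °C; then camphorsulfonic acid (cat.), CH2Cl2, 25 °C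
Reagents that add atoms: none
Why: Fluoride removes both silyl ethers and the freed tertiary 11-OH opens the epoxide 5-exo at C5 with inversion under acid catalysis, which forms the 5β,11-ether and leaves the 4α-OH.

Step 16
Reactants: 25 (11S)-5β,11-epoxy-2β,4α-dihydroxy-1αH,7αH,8αH-guaian-12,8-olide; 26 angelic acid
Product: 27 2α-angeloyloxy-5β,11-epoxy-4α-hydroxy-1αH,7αH,8αH-guaian-12,8-olide (1R,2S,4R,5R,7S,8R,10R,11S)
Conditions: PPh3, diisopropyl azodicarboxylate, toluene, 0 → 25 °C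
Reagents that add atoms: angelic acid C/C=C(/C)C(O)=O
Why: Mitsunobu esterification displaces the activated 2β-oxygen by angelate with inversion to give the 2α-ester, and the tertiary 4-OH cannot react.

## Compound list

1 | (R)-4-(tert-butyldimethylsilyloxy)cyclopent-2-en-1-one | CC(C)(C)[Si](C)(C)O[C@@H]1CC(=O)C=C1 | starting material
2 | (R)-4-(tert-butyldimethylsilyloxy)-2-iodocyclopent-2-en-1-one | CC(C)(C)[Si](C)(C)O[C@@H]1CC(=O)C(I)=C1 | intermediate
3 | allyltributylstannane | C=CC[Sn](CCCC)(CCCC)CCCC | starting material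
4 | (R)-4-(tert-butyldimethylsilyloxy)-2-(prop-2-enyl)cyclopent-2-en-1-one | CC(C)(C)[Si](C)(C)O[C@@H]1CC(=O)C(CC=C)=C1 | intermediate
5 | propanoyl chloride | CCC(Cl)=O | starting material
6 | lithium (1S,4R)-4-(tert-butyldimethylsilyloxy)-1-methyl-2-(prop-2-enyl)cyclopent-2-en-1-olate | [Li]O[C@@]1(C)C[C@@H](O[Si](C)(C)C(C)(C)C)C=C1CC=C | intermediate
7 | (1S,4R)-4-(tert-butyldimethylsilyloxy)-1-methyl-2-(prop-2-enyl)cyclopent-2-enyl propanoate | CCC(=O)O[C@@]1(C)C[C@@H](O[Si](C)(C)C(C)(C)C)C=C1CC=C | intermediate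
8 | (Z)-trimethylsilyl ketene acetal of 7 | C/C=C(\O[Si](C)(C)C)O[C@@]1(C)C[C@@H](O[Si](C)(C)C(C)(C)C)C=C1CC=C | intermediate
9 | (2S)-2-[(1S,5R)-5-(tert-butyldimethylsilyloxy)-3-methyl-2-(prop-2-enyl)cyclopent-2-enyl]propanoic acid | C[C@H](C(O)=O)[C@H]1C(CC=C)=C(C)C[C@H]1O[Si](C)(C)C(C)(C)C | intermediate
10 | N,O-dimethylhydroxylamine hydrochloride | CNOC.Cl | starting material
11 | (2S)-2-[(1S,5R)-5-(tert-butyldimethylsilyloxy)-3-methyl-2-(prop-2-enyl)cyclopent-2-enyl]-N-methoxy-N-methylpropanamide | C[C@H](C(=O)N(C)OC)[C@H]1C(CC=C)=C(C)C[C@H]1O[Si](C)(C)C(C)(C)C | intermediate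
12 | vinylmagnesium bromide | C=C[Mg]Br | starting material
13 | (4S)-4-[(1S,5R)-5-(tert-butyldimethylsilyloxy)-3-methyl-2-(prop-2-enyl)cyclopent-2-enyl]pent-1-en-3-one | C[C@H](C(=O)C=C)[C@H]1C(CC=C)=C(C)C[C@H]1O[Si](C)(C)C(C)(C)C | intermediate
14 | 2β-(tert-butyldimethylsilyloxy)-11,12,13-trinor-1αH-guaia-4,7-dien-9-one (1S,2R,10S) | C[C@@H]1C(=O)C=CCC2=C(C)C[C@@H](O[Si](C)(C)C(C)(C)C)[C@@H]12 | intermediate
15 | 2β-(tert-butyldimethylsilyloxy)-11,12,13-trinor-1αH-guaia-4,7-dien-9β-ol (1S,2R,9S,10S) | C[C@@H]1[C@@H](O)C=CCC2=C(C)C[C@@H](O[Si](C)(C)C(C)(C)C)[C@@H]12 | intermediate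
16 | 2-(tert-butyldimethylsilyloxy)acetic acid | CC(C)(C)[Si](C)(C)OCC(O)=O | starting material
17 | 2β-(tert-butyldimethylsilyloxy)-11,12,13-trinor-1αH-guaia-4,7-dien-9β-yl (tert-butyldimethylsilyloxy)acetate | C[C@@H]1[C@@H](OC(=O)CO[Si](C)(C)C(C)(C)C)C=CCC2=C(C)C[C@@H](O[Si](C)(C)C(C)(C)C)[C@@H]12 | intermediate
18 | trimethylsilyl ketene acetal of 17 | C[C@@H]1[C@@H](OC(O[Si](C)(C)C)=CO[Si](C)(C)C(C)(C)C)C=CCC2=C(C)C[C@@H](O[Si](C)(C)C(C)(C)C)[C@@H]12 | intermediate
19 | 2β,11-bis(tert-butyldimethylsilyloxy)-13-nor-1αH,7αH-guaia-4,8-dien-12-oic acid (C11 epimers) | C[C@@H]1C=C[C@@H](C(O[Si](C)(C)C(C)(C)C)C(O)=O)CC2=C(C)C[C@@H](O[Si](C)(C)C(C)(C)C)[C@@H]12 | intermediate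
20 | 9α-iodo-2β,11-bis(tert-butyldimethylsilyloxy)-13-nor-1αH,7αH,8αH-guai-4-en-12,8-olide (C11 epimers) | C[C@@H]1[C@H](I)[C@H]2OC(=O)C(O[Si](C)(C)C(C)(C)C)[C@H]2CC3=C(C)C[C@@H](O[Si](C)(C)C(C)(C)C)[C@@H]13 | intermediate
21 | 2β,11-bis(tert-butyldimethylsilyloxy)-13-nor-1αH,7αH,8αH-guai-4-en-12,8-olide (C11 epimers) | C[C@@H]1C[C@H]2OC(=O)C(O[Si](C)(C)C(C)(C)C)[C@H]2CC3=C(C)C[C@@H](O[Si](C)(C)C(C)(C)C)[C@@H]13 | intermediate
22 | (11S)-2β,11-bis(tert-butyldimethylsilyloxy)-1αH,7αH,8αH-guai-4-en-12,8-olide | C[C@@H]1C[C@H]2OC(=O)[C@@](C)(O[Si](C)(C)C(C)(C)C)[C@H]2CC3=C(C)C[C@@H](O[Si](C)(C)C(C)(C)C)[C@@H]13 | intermediate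
23 | (11S)-4α,5α-epoxy-2β,11-bis(tert-butyldimethylsilyloxy)-1αH,7αH,8αH-guaian-12,8-olide | C[C@@H]1C[C@H]2OC(=O)[C@@](C)(O[Si](C)(C)C(C)(C)C)[C@H]2C[C@]34O[C@]4(C)C[C@@H](O[Si](C)(C)C(C)(C)C)[C@@H]13 | intermediate
24 | (11S)-4α,5α-epoxy-2β,11-dihydroxy-1αH,7αH,8αH-guaian-12,8-olide | C[C@@H]1C[C@H]2OC(=O)[C@@](C)(O)[C@H]2C[C@]34O[C@]4(C)C[C@@H](O)[C@@H]13 | intermediate
25 | (11S)-5β,11-epoxy-2β,4α-dihydroxy-1αH,7αH,8αH-guaian-12,8-olide | O[C@@H]1C[C@@](C)(O)[C@@]23C[C@H]4[C@@H](C[C@@H](C)[C@H]12)OC(=O)[C@@]4(C)O3 | intermediate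
26 | angelic acid, (Z)-2-methylbut-2-enoic acid | C/C=C(/C)C(O)=O | starting material
27 | CNP0293659.1, 2α-angeloyloxy-5β,11-epoxy-4α-hydroxy-1αH,7αH,8αH-guaian-12,8-olide (1R,2S,4R,5R,7S,8R,10R,11S) | C/C=C(/C)C(=O)O[C@H]1C[C@@](C)(O)[C@@]23C[C@H]4[C@@H](C[C@@H](C)[C@H]12)OC(=O)[C@@]4(C)O3 | target

## Step count and risks

Total step count: 16. Longest linear sequence: 16 steps (1 → 27).

Steps most likely to fail:

- **Step 4.** The first Ireland–Claisen rearrangement has to form a C–C bond at C1 next to the cis silyloxy group from a hindered tertiary ester, and it also sets C10. The fallback sets out from 4 and comes back at 11. MeLi addition to 4 and trapping with methyl chloroformate gives the tertiary allylic methyl carbonate F1. Pd(PPh3)4 with sodium dimethyl methylmalonate (Tsuji–Trost allylation, net retention, attack at the less hindered C1 terminus) gives the malonate F2. Krapcho demethoxycarbonylation (LiCl, wet DMSO, 150 °C) gives the methyl ester F3 as a C10 mixture. MeNHOMe·HCl with iPrMgCl converts it into 11 (10-epimers). The 10α-methyl isomer is then secured by base equilibration (DBU) of the ketone α-center at enone 14.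

- **Step 11.** Iodolactonization may be diverted by the more electron-rich C4=C5 alkene (iodonium formation there, or a six-membered lactone at C5). The fallback sets out from 17 and comes back at 23. mCPBA epoxidizes the tetrasubstituted alkene of 17 first, on the α face, to the epoxy ester F4. Ireland–Claisen rearrangement as in step 10 gives the epoxy acid F5 (buffered work-up, used at once). Iodolactonization then meets a single alkene and gives the epoxy iodolactone F6. Bu3SnH gives the epoxy lactone F7, and methylation as in step 13 gives 23.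

- **Step 16.** Mitsunobu inversion at the hindered C2 with angelic acid may give elimination or some tiglate. The fallback sets out from 25 and comes back at 27. Dess–Martin oxidation gives the 2-ketone F8. Chelation-controlled reduction (Et2BOMe, NaBH4, THF–MeOH, −78 °C; boron bridges the 4α-OH and the ketone, so hydride enters on the β face) gives the 2α,4α-diol F9. Yamaguchi esterification (angelic acid, 2,4,6-trichlorobenzoyl chloride, Et3N, then 4-(dimethylamino)pyridine) acylates only the secondary 2α-OH and gives 27.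

Further compounds

F1 | step 4 | (1S,4R)-4-(tert-butyldimethylsilyloxy)-1-methyl-2-(prop-2-enyl)cyclopent-2-enyl methyl carbonate | COC(=O)O[C@@]1(C)C[C@@H](O[Si](C)(C)C(C)(C)C)C=C1CC=C
F2 | step 4 | dimethyl 2-methyl-2-[(1R,5R)-5-(tert-butyldimethylsilyloxy)-3-methyl-2-(prop-2-enyl)cyclopent-2-enyl]propanedioate | COC(=O)C(C)(C(=O)OC)[C@H]1C(CC=C)=C(C)C[C@H]1O[Si](C)(C)C(C)(C)C
F3 | step 4 | methyl 2-[(1S,5R)-5-(tert-butyldimethylsilyloxy)-3-methyl-2-(prop-2-enyl)cyclopent-2-enyl]propanoate (C2 epimers) | COC(=O)C(C)[C@H]1C(CC=C)=C(C)C[C@H]1O[Si](C)(C)C(C)(C)C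
F4 | step 11 | 4α,5α-epoxy-2β-(tert-butyldimethylsilyloxy)-11,12,13-trinor-1αH-guai-7-en-9β-yl (tert-butyldimethylsilyloxy)acetate | C[C@@H]1[C@@H](OC(=O)CO[Si](C)(C)C(C)(C)C)C=CC[C@]23O[C@]3(C)C[C@@H](O[Si](C)(C)C(C)(C)C)[C@@H]12
F5 | step 11 | 4α,5α-epoxy-2β,11-bis(tert-butyldimethylsilyloxy)-13-nor-1αH,7αH-guai-8-en-12-oic acid (C11 epimers) | C[C@@H]1C=C[C@@H](C(O[Si](C)(C)C(C)(C)C)C(O)=O)C[C@]23O[C@]3(C)C[C@@H](O[Si](C)(C)C(C)(C)C)[C@@H]12
F6 | step 11 | 4α,5α-epoxy-9α-iodo-2β,11-bis(tert-butyldimethylsilyloxy)-13-nor-1αH,7αH,8αH-guaian-12,8-olide (C11 epimers) | C[C@@H]1[C@H](I)[C@H]2OC(=O)C(O[Si](C)(C)C(C)(C)C)[C@H]2C[C@]34O[C@]4(C)C[C@@H](O[Si](C)(C)C(C)(C)C)[C@@H]13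
F7 | step 11 | 4α,5α-epoxy-2β,11-bis(tert-butyldimethylsilyloxy)-13-nor-1αH,7αH,8αH-guaian-12,8-olide (C11 epimers) | C[C@@H]1C[C@H]2OC(=O)C(O[Si](C)(C)C(C)(C)C)[C@H]2C[C@]34O[C@]4(C)C[C@@H](O[Si](C)(C)C(C)(C)C)[C@@H]13
F8 | step 16 | (11S)-5β,11-epoxy-4α-hydroxy-2-oxo-1αH,7αH,8αH-guaian-12,8-olide | O=C1C[C@@](C)(O)[C@@]23C[C@H]4[C@@H](C[C@@H](C)[C@H]12)OC(=O)[C@@]4(C)O3
F9 | step 16 | (11S)-5β,11-epoxy-2α,4α-dihydroxy-1αH,7αH,8αH-guaian-12,8-olide | O[C@H]1C[C@@](C)(O)[C@@]23C[C@H]4[C@@H](C[C@@H](C)[C@H]12)OC(=O)[C@@]4(C)O3
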